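The leftover of electrophile is what I watch: in the blue run 4% of the charge still stands at 120 min, and I want to know how much of such a remainder survives to 4.0 h in dusk, winter and autumn.

| flask | electrophile | nucleophile | free base | protic impurity | remark | time |
|---|---|---|---|---|---|---|
| blue | 0.020 M | 0.036 M | 0.025 M | 10 mM | run made earlier |  |
| violet | 0.020 M | 0.036 M | 0.11 M | 10 mM | run made earlier |  |
| dusk | 0.020 M | 0.0360 M | 0.0800 M | 10.0 mM |  | 4.0 h |
| winter | 0.020 M | 0.0360 M | 0.160 M | 10.0 mM |  | 4.0 h |
| autumn | 0.020 M | 0.0360 M | 0.0400 M | 10.0 mM |  | 4.0 h |

| run | time / min | electrophile / % | target / % |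
|---|---|---|---|
| blue | 30.0 | 28 | 32 |
| blue | 60.0 | 15 | 37 |
| blue | 90.0 | 10 | 40 |
| blue | 120 | 4 | 43 |
| violet | 10.0 | 55 | 14 |
| violet | 20.0 | 38 | 21 |
| violet | 50.0 | 13 | 35 |
| violet | 120 | 3 | 44 |

(standard deviation of a reading: 2 percentage points)

- part of the electrophile that has reacted at the end, dusk
- part of the electrophile that has reacted at the end, winter
- part of the electrophile that has reacted at the end, autumn
- what raising the concentration of free base from its lowest to its highest value here does to the part of the electrophile that has reacted (changes below 5 percentage points count as none) (it falls / it rises / no change)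

I carry one quantity, the tail time constant: the time in which the remaining fraction of electrophile falls by a factor e late in a run, a pseudo-first-order reading of the decay. The answer is one minus the last remainder times the decay over the time still to run, so two numbers enter, and I ask first how well each must be known. If the last blue reading is off by one scatter, 2 percentage points, the answer moves by 0.14 points. If the constant is twice as long as the readings suggest, it moves by 0.78 points, so the constant matters more, though neither comes near the margin of 5 points. Free base shows little so far: with 0.025 M and 0.11 M, the blue and violet runs leave 4% and 3%, a gap smaller than the scatter.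

Now the number. The time for a factor e in the blue remainder, from 60.0 min to 120 min, is 45.4 min, and the violet run reads 47.7 min. From the blue figure I reckon a remainder of 0.284%, so I expect 99.7% reacted in dusk, winter and autumn alike, though winter's base lies above both runs. The first 30.0 min of the blue run read 23.6 min, shorter than the tail, so in these readings the constant lengthens and my remainder may be on the low side.

The forecast says 99.5% for dusk, 99.5% for winter, 99.4% for autumn and no change, holding that “Extrapolating from 3–4% at 120 min gives well under 1% left at 240 min”. Its dusk figure leaves 0.500% of the charge, where I reckon 0.284%.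

The flasks give 99.3% in dusk, 99.3% in winter and 99.2% in autumn, so no change, with a change of 0.15 points.

    electrophile + nucleophile → acid set free + target (k = 0.00990 L mol⁻¹ s⁻¹)
    nucleophile + acid set free ⇌ protonated nucleophile, settled at all times (K = 1.50 × 10⁵ L mol⁻¹)
    acid set free + free base ⇌ salt of the base, settled at all times (K = 6.40 × 10⁵ L mol⁻¹)
    free base ⇌ dormant form (K = 0.720, k = 6.70 × 10⁻⁴ s⁻¹)
    acid set free + target → side product (k = 0.430 L mol⁻¹ s⁻¹)
    electrophile + protic impurity → quenched substrate (k = 0.130 L mol⁻¹ s⁻¹)

Dusk holds 4.84% of its electrophile at 2.00 h and 0.706% at 4.00 h, a tail time constant of 62.4 min, longer than the 45.4 min read from blue. Carrying this longer constant to winter, whose remainder is 0.655% at 4.00 h, I get 0.00205% left at 10 h. The winter reading at that time shows >99.9% reacted.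

Readings and results were computed on assumed constants; scatter was added.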